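**Strategy.** Lappaol A is cut at the lactone β‑benzyl bond (aryl Grignard plus an epichlorohydrin‑derived cyclopropane lactone) and, centrally, at C3–C3a of the dihydrobenzofuran. C3, its CH2OH carbon and the trans C2 aryl group are read as C3, C4 and C2 of a (2S)‑flavanone. One iodine(III) oxidation shifts ring carbon C4a from C4 to C3, which contracts the pyranone to the dihydrofuran, expels C4 as a methyl ester and sets C3 trans to C2. The precursor is (2S)‑6‑bromo‑8‑methoxyflavanone carrying a mesylated guaiacyl ring, made by asymmetric aryl addition to the chromone.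

Key step: step 5

Remarks and assumptions (chemistry only):
- Dimethyl malonate is used as a fifth commercial starting material.
- The sense of induction of the diene ligand in step 4 is taken from cyclic‑enone precedent. It would be checked by chiral HPLC on the first run, and the ligand antipode used if it proves opposite.
- The precursor design is kept, for three reasons. Bromine is fixed on the acetophenone, para to OH, before the chromone exists. The mesylate deactivates the C2 aryl ring, disfavours ionisation of the benzylic C2–O bond and tolerates acid and iodine(III). It is exchanged for silyl only once no enolisable ester remains.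
- CIP descriptors change by priority only, with no change in geometry, at C3 (S in ester 10, R from carbinol 11 onward) and at C2 of intermediate 9.
- Abbreviations: Ms = methylsulfonyl, TIPS = triisopropylsilyl.

**Route**

Step 1
Reactants: 1 1-(2-hydroxy-3-methoxyphenyl)ethanone
Product: 2 1-(5-bromo-2-hydroxy-3-methoxyphenyl)ethanone
Conditions: NBS (1.05 equiv), MeCN, 0 °C to rt
Reagents that add atoms: N-bromosuccinimide, O=C1CCC(=O)N1Br
Why: Electrophilic aromatic bromination should go para to the phenolic OH (C5, meta to the acetyl group), because both ortho positions of the OH are substituted and the OH is the strongest director.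

Step 2
Reactants: 2 1-(5-bromo-2-hydroxy-3-methoxyphenyl)ethanone
Product: 4 6-bromo-8-methoxy-4H-chromen-4-one, via enaminone 3 (not isolated)
Conditions: DMF-DMA (1.5 equiv), toluene, 100 °C; then conc. HCl, CH2Cl2, 40 °C
Reagents that add atoms: N,N-dimethylformamide dimethyl acetal, COC(OC)N(C)C
Why: Enaminone condensation at the acetyl CH3 followed by acid-promoted intramolecular oxa-Michael addition and loss of dimethylamine is the standard chromone synthesis from 2'-hydroxyacetophenones.

Step 3
Reactants: 5 2-methoxy-4-(4,4,5,5-tetramethyl-1,3,2-dioxaborolan-2-yl)phenol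
Product: 6 2-methoxy-4-(4,4,5,5-tetramethyl-1,3,2-dioxaborolan-2-yl)phenyl methanesulfonate
Conditions: MsCl (1.2 equiv), Et3N (1.5 equiv), CH2Cl2, 0 °C
Reagents that add atoms: methanesulfonyl chloride, CS(=O)(=O)Cl
Why: O-Sulfonylation of the phenol should leave the pinacol boronate untouched and gives the electron-poor aryl donor needed later.

Step 4
Reactants: 4 6-bromo-8-methoxy-4H-chromen-4-one; 6 2-methoxy-4-(pinacolboryl)phenyl methanesulfonate (1.5 equiv)
Product: 7 (2S)-6-bromo-8-methoxy-2-[3-methoxy-4-(methylsulfonyloxy)phenyl]chroman-4-one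
Conditions: [RhCl(C2H4)2]2 (2.5 mol%), (S,S)-Ph-bod* chiral diene (5.5 mol%), aq. K3PO4 (0.5 equiv), dioxane, 50 °C; quench with aq. NH4Cl
Reagents that add atoms: none
Why: Hayashi–Miyaura rhodium-catalysed asymmetric 1,4-addition: the aryl–rhodium species adds to C2 of the chromone on the face left open by the chiral diene, which sets C2 as S, and the oxa-π-allyl rhodium is protonated by water; the weak base and buffered quench are chosen to limit retro-oxa-Michael opening of the product.

Step 5
Reactants: 7 (2S)-6-bromo-8-methoxy-2-[3-methoxy-4-(methylsulfonyloxy)phenyl]chroman-4-one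
Product: 10 methyl (2S,3S)-5-bromo-7-methoxy-2-[3-methoxy-4-(methylsulfonyloxy)phenyl]-2,3-dihydro-1-benzofuran-3-carboxylate, via methyl enol ether 8 (not isolated), via trans C3-iodanyl dimethyl ketal 9 (not isolated)
Conditions: PhI(OAc)2 (1.2 equiv), conc. H2SO4 (1.5 equiv), HC(OMe)3, 0 °C to rt; aq. NaHCO3
Reagents that add atoms: trimethyl orthoformate, COC(OC)OC
Why: Acid and orthoformate turn the ketone into its dimethyl ketal and methyl enol ether 8, whose C3 is attacked by the iodine(III) electrophile anti to the C2 aryl group; methanol capture gives the 2,3-trans iodanyl ketal 9, whose equatorial C3–I bond lies antiperiplanar to the C4–C4a ring bond. Carbon C4a then shifts from C4 to C3 as iodobenzene departs, through a phenonium-like bridged transition state, and the dimethoxycarbenium ion left at C4 is demethylated to the methyl ester; the closest known reaction type is the iodine(III)- or thallium(III)-mediated oxidative 1,2-aryl shift of aryl ketones in orthoformate, in its flavanone ring-contraction form. The five-membered ring is not closed end to end but by this 1,2-shift, a 3-exo-tet attack of C4a on C3 that converts the six-membered ring into the dihydrofuran. C3 is the only new stereocentre and is controlled by C2: anti addition of iodine followed by inversion at C3 places the ester trans to the aryl group, and the enolisable ester can equilibrate to the same, more stable trans isomer. The step needs migration of the fused arene in preference to a 2,3-shift of the C2 aryl group (isoflavone), loss of the C2 hydrogen (flavone) and solvent capture at C3; the ring oxygen ortho to C4a makes that carbon a good migrating group, while the mesylate makes the C2 aryl ring a poor one and disfavours ionisation of the C2–O bond, so C2 should keep its configuration.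

Step 6
Reactants: 10 methyl (2S,3S)-5-bromo-7-methoxy-2-[3-methoxy-4-(methylsulfonyloxy)phenyl]-2,3-dihydro-1-benzofuran-3-carboxylate
Product: 11 4-[(2S,3R)-5-bromo-3-(hydroxymethyl)-7-methoxy-2,3-dihydro-1-benzofuran-2-yl]-2-methoxyphenyl methanesulfonate
Conditions: DIBAL-H (3 equiv), CH2Cl2, −78 to 0 °C; Rochelle salt
Reagents that add atoms: none
Why: Hydride reduction of the ester to the primary alcohol under non-basic conditions should avoid enolisation at C3 and leave the aryl mesylate and aryl bromide intact.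

Step 7
Reactants: 11 4-[(2S,3R)-5-bromo-3-(hydroxymethyl)-7-methoxy-2,3-dihydro-1-benzofuran-2-yl]-2-methoxyphenyl methanesulfonate
Product: 12 4-[(2S,3R)-5-bromo-3-(hydroxymethyl)-7-methoxy-2,3-dihydro-1-benzofuran-2-yl]-2-methoxyphenol
Conditions: 2 M aq. KOH (5 equiv), MeOH/THF, 50 °C; aq. NH4Cl
Reagents that add atoms: none
Why: Base-mediated cleavage of the aryl sulfonate (sulfene E1cB or attack at sulfur) frees the phenol, and with the ester gone no enolisable centre is exposed to the base.

Step 8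
Reactants: 12 4-[(2S,3R)-5-bromo-3-(hydroxymethyl)-7-methoxy-2,3-dihydro-1-benzofuran-2-yl]-2-methoxyphenol
Product: 13 (2S,3R)-5-bromo-7-methoxy-2-[3-methoxy-4-(TIPS-oxy)phenyl]-3-[(TIPS-oxy)methyl]-2,3-dihydro-1-benzofuran
Conditions: TIPSCl (2.5 equiv), imidazole (5 equiv), DMF, rt to 40 °C
Reagents that add atoms: chlorotriisopropylsilane, CC(C)[Si](Cl)(C(C)C)C(C)C
Why: Imidazole-promoted silylation should cap both the phenol and the primary alcohol with groups that tolerate organomagnesium, chloride at high temperature and amide bases.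

Step 9
Reactants: 14 dimethyl malonate; 15 (R)-epichlorohydrin
Product: 18 methyl (1S,5R)-2-oxo-3-oxabicyclo[3.1.0]hexane-1-carboxylate, via glycidylmalonate 16 (not isolated), via cyclopropylcarbinol diester 17 (not isolated)
Conditions: NaOMe (1.0 equiv), MeOH, 0 °C to reflux
Reagents that add atoms: none
Why: Malonate alkylation cascade: the anion opens the epoxide at its CH2 terminus, the alkoxide displaces chloride to give a new epoxide (16), a second deprotonation closes the cyclopropane by 3-exo-tet attack with inversion at the stereogenic carbon (17) and the cis alkoxide lactonises, so C5 comes from the epichlorohydrin centre by one inversion and C1 follows from the cis ring fusion.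

Step 10
Reactants: 13 (2S,3R)-5-bromo-7-methoxy-2-[3-methoxy-4-(TIPS-oxy)phenyl]-3-[(TIPS-oxy)methyl]-2,3-dihydro-1-benzofuran; 18 methyl (1S,5R)-2-oxo-3-oxabicyclo[3.1.0]hexane-1-carboxylate (1.3 equiv)
Product: 20 methyl (3S,4R)-4-({(2S,3R)-7-methoxy-2-[3-methoxy-4-(TIPS-oxy)phenyl]-3-[(TIPS-oxy)methyl]-2,3-dihydro-1-benzofuran-5-yl}methyl)-2-oxooxolane-3-carboxylate, via arylmagnesium bromide 19 (not isolated)
Conditions: Mg turnings (DIBAL-H-activated), LiCl, THF, rt; then 18, CuI (20 mol%), THF, −40 to 0 °C; aq. NH4Cl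
Reagents that add atoms: none
Why: Copper-catalysed homoconjugate addition of the aryl Grignard reagent to the doubly activated cyclopropane at its unsubstituted CH2 should give the malonate-type enolate; the C5 centre of 18 is untouched and becomes lactone C4 (R), while C3 is epimerisable (mainly trans) and is removed in the next step.

Step 11
Reactants: 20 methyl (3S,4R)-4-(arylmethyl)-2-oxooxolane-3-carboxylate described in step 10
Product: 21 (4R)-4-({(2S,3R)-7-methoxy-2-[3-methoxy-4-(TIPS-oxy)phenyl]-3-[(TIPS-oxy)methyl]-2,3-dihydro-1-benzofuran-5-yl}methyl)oxolan-2-one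
Conditions: LiCl (3 equiv), H2O (2 equiv), DMSO, 130 °C
Reagents that add atoms: none
Why: Krapcho dealkoxycarbonylation (chloride demethylation of the doubly activated ester, decarboxylation, protonation) should leave C4 unaffected, and the bulky TIPS ethers are expected to withstand chloride and the weakly basic medium.

Step 12
Reactants: 22 vanillin
Product: 23 3-methoxy-4-(TIPS-oxy)benzaldehyde
Conditions: TIPSCl (1.2 equiv), imidazole (2.5 equiv), DMF, rt
Reagents that add atoms: chlorotriisopropylsilane, CC(C)[Si](Cl)(C(C)C)C(C)C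
Why: Routine silylation of the phenol.

Step 13
Reactants: 23 3-methoxy-4-(TIPS-oxy)benzaldehyde
Product: 24 [3-methoxy-4-(TIPS-oxy)phenyl]methanol
Conditions: NaBH4, MeOH, 0 °C
Reagents that add atoms: none
Why: Borohydride reduction of the aldehyde should not affect the aryl silyl ether at 0 °C.

Step 14
Reactants: 24 [3-methoxy-4-(TIPS-oxy)phenyl]methanol
Product: 25 4-(bromomethyl)-2-methoxy-1-(TIPS-oxy)benzene
Conditions: CBr4 (1.2 equiv), PPh3 (1.2 equiv), CH2Cl2, 0 °C; used at once
Reagents that add atoms: carbon tetrabromide, BrC(Br)(Br)Br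
Why: Appel bromination under neutral conditions should convert the benzylic alcohol without cleaving the silyl ether.

Step 15
Reactants: 21 (4R)-4-(arylmethyl)oxolan-2-one described in step 11; 25 4-(bromomethyl)-2-methoxy-1-(TIPS-oxy)benzene (1.2 equiv)
Product: 27 (3R,4R)-3-{[3-methoxy-4-(TIPS-oxy)phenyl]methyl}-4-({(2S,3R)-7-methoxy-2-[3-methoxy-4-(TIPS-oxy)phenyl]-3-[(TIPS-oxy)methyl]-2,3-dihydro-1-benzofuran-5-yl}methyl)oxolan-2-one, via lithium enolate 26 (not isolated)
Conditions: LiHMDS (1.1 equiv), THF, −78 °C; then 25, DMPU, −78 to −40 °C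
Reagents that add atoms: none
Why: Lactone enolate alkylation, in which the benzylic bromide should approach anti to the C4 substituent and so set C3 as R (trans), as is general for β-benzyl-γ-butyrolactones.

Step 16
Reactants: 27 tris-TIPS ether described in step 15
Product: 28 lappaol A, (3R,4R)-3-[(4-hydroxy-3-methoxyphenyl)methyl]-4-{[(2S,3R)-2-(4-hydroxy-3-methoxyphenyl)-3-(hydroxymethyl)-7-methoxy-2,3-dihydro-1-benzofuran-5-yl]methyl}oxolan-2-one
Conditions: TBAF (4 equiv), AcOH (4 equiv), THF, 0 °C to rt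
Reagents that add atoms: none
Why: Fluoride-mediated cleavage of the three Si–O bonds, buffered with acetic acid so that neither the lactone α-centre nor the phenylcoumaran ring should suffer from phenoxide or basic fluoride.

**Compound list**

1 | 1-(2-hydroxy-3-methoxyphenyl)ethanone | CC(=O)c1cccc(OC)c1O | starting material
2 | 1-(5-bromo-2-hydroxy-3-methoxyphenyl)ethanone | CC(=O)c1cc(Br)cc(OC)c1O | intermediate
3 | (E)-1-(5-bromo-2-hydroxy-3-methoxyphenyl)-3-(dimethylamino)prop-2-en-1-one | CN(C)/C=C/C(=O)c1cc(Br)cc(OC)c1O | intermediate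
4 | 6-bromo-8-methoxy-4H-chromen-4-one | O=c1ccoc2c(OC)cc(Br)cc12 | intermediate
5 | 2-methoxy-4-(4,4,5,5-tetramethyl-1,3,2-dioxaborolan-2-yl)phenol | COc1cc(B2OC(C)(C)C(C)(C)O2)ccc1O | starting material
6 | 2-methoxy-4-(4,4,5,5-tetramethyl-1,3,2-dioxaborolan-2-yl)phenyl methanesulfonate | COc1cc(B2OC(C)(C)C(C)(C)O2)ccc1OS(C)(=O)=O | intermediate
7 | (2S)-6-bromo-8-methoxy-2-[3-methoxy-4-(methylsulfonyloxy)phenyl]chroman-4-one | O=C1C[C@@H](c2ccc(OS(C)(=O)=O)c(OC)c2)Oc2c(OC)cc(Br)cc12 | intermediate
8 | (2S)-6-bromo-4,8-dimethoxy-2-[3-methoxy-4-(methylsulfonyloxy)phenyl]-2H-chromene | COC1=C[C@@H](c2ccc(OS(C)(=O)=O)c(OC)c2)Oc2c(OC)cc(Br)cc12 | intermediate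
9 | (2R,3R)-3-[acetoxy(phenyl)-λ3-iodanyl]-6-bromo-4,4,8-trimethoxy-2-[3-methoxy-4-(methylsulfonyloxy)phenyl]chromane (2,3-trans) | COC1(OC)[C@H](I(OC(C)=O)c2ccccc2)[C@@H](c2ccc(OS(C)(=O)=O)c(OC)c2)Oc2c(OC)cc(Br)cc12 | intermediate
10 | methyl (2S,3S)-5-bromo-7-methoxy-2-[3-methoxy-4-(methylsulfonyloxy)phenyl]-2,3-dihydro-1-benzofuran-3-carboxylate (trans) | COC(=O)[C@@H]1[C@@H](c2ccc(OS(C)(=O)=O)c(OC)c2)Oc2c(OC)cc(Br)cc12 | intermediate
11 | 4-[(2S,3R)-5-bromo-3-(hydroxymethyl)-7-methoxy-2,3-dihydro-1-benzofuran-2-yl]-2-methoxyphenyl methanesulfonate | OC[C@@H]1[C@@H](c2ccc(OS(C)(=O)=O)c(OC)c2)Oc2c(OC)cc(Br)cc12 | intermediate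
12 | 4-[(2S,3R)-5-bromo-3-(hydroxymethyl)-7-methoxy-2,3-dihydro-1-benzofuran-2-yl]-2-methoxyphenol | OC[C@@H]1[C@@H](c2ccc(O)c(OC)c2)Oc2c(OC)cc(Br)cc12 | intermediate
13 | (2S,3R)-5-bromo-7-methoxy-2-[3-methoxy-4-(triisopropylsilyloxy)phenyl]-3-[(triisopropylsilyloxy)methyl]-2,3-dihydro-1-benzofuran | CC(C)[Si](OC[C@@H]1[C@@H](c2ccc(O[Si](C(C)C)(C(C)C)C(C)C)c(OC)c2)Oc2c(OC)cc(Br)cc12)(C(C)C)C(C)C | intermediate
14 | dimethyl malonate | COC(=O)CC(=O)OC | starting material
15 | (R)-epichlorohydrin | ClC[C@H]1CO1 | starting material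
16 | dimethyl 2-{[(2R)-oxiran-2-yl]methyl}propanedioate | COC(=O)C(C[C@@H]1CO1)C(=O)OC | intermediate
17 | dimethyl (2R)-2-(hydroxymethyl)cyclopropane-1,1-dicarboxylate (as its sodium alkoxide) | COC(=O)C1(C[C@H]1CO)C(=O)OC | intermediate
18 | methyl (1S,5R)-2-oxo-3-oxabicyclo[3.1.0]hexane-1-carboxylate | COC(=O)[C@]12C[C@H]1COC2=O | intermediate
19 | {(2S,3R)-7-methoxy-2-[3-methoxy-4-(triisopropylsilyloxy)phenyl]-3-[(triisopropylsilyloxy)methyl]-2,3-dihydro-1-benzofuran-5-yl}magnesium bromide | CC(C)[Si](OC[C@@H]1[C@@H](c2ccc(O[Si](C(C)C)(C(C)C)C(C)C)c(OC)c2)Oc2c(OC)cc([Mg]Br)cc12)(C(C)C)C(C)C | intermediate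
20 | methyl (3S,4R)-4-({(2S,3R)-7-methoxy-2-[3-methoxy-4-(triisopropylsilyloxy)phenyl]-3-[(triisopropylsilyloxy)methyl]-2,3-dihydro-1-benzofuran-5-yl}methyl)-2-oxooxolane-3-carboxylate (trans shown; C3 epimerisable) | COC(=O)[C@H]1C(=O)OC[C@@H]1Cc1cc(OC)c2c(c1)[C@H](CO[Si](C(C)C)(C(C)C)C(C)C)[C@@H](c1ccc(O[Si](C(C)C)(C(C)C)C(C)C)c(OC)c1)O2 | intermediate
21 | (4R)-4-({(2S,3R)-7-methoxy-2-[3-methoxy-4-(triisopropylsilyloxy)phenyl]-3-[(triisopropylsilyloxy)methyl]-2,3-dihydro-1-benzofuran-5-yl}methyl)oxolan-2-one | O=C1C[C@@H](Cc2cc(OC)c3c(c2)[C@H](CO[Si](C(C)C)(C(C)C)C(C)C)[C@@H](c2ccc(O[Si](C(C)C)(C(C)C)C(C)C)c(OC)c2)O3)CO1 | intermediate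
22 | vanillin | COc1cc(C=O)ccc1O | starting material
23 | 3-methoxy-4-(triisopropylsilyloxy)benzaldehyde | COc1cc(C=O)ccc1O[Si](C(C)C)(C(C)C)C(C)C | intermediate
24 | [3-methoxy-4-(triisopropylsilyloxy)phenyl]methanol | COc1cc(CO)ccc1O[Si](C(C)C)(C(C)C)C(C)C | intermediate
25 | 4-(bromomethyl)-2-methoxy-1-(triisopropylsilyloxy)benzene | COc1cc(CBr)ccc1O[Si](C(C)C)(C(C)C)C(C)C | intermediate
26 | lithium enolate of 21 (lithium (4R)-4-(arylmethyl)-4,5-dihydrofuran-2-olate) | [Li]OC1=C[C@@H](Cc2cc(OC)c3c(c2)[C@H](CO[Si](C(C)C)(C(C)C)C(C)C)[C@@H](c2ccc(O[Si](C(C)C)(C(C)C)C(C)C)c(OC)c2)O3)CO1 | intermediate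
27 | (3R,4R)-3-{[3-methoxy-4-(triisopropylsilyloxy)phenyl]methyl}-4-({(2S,3R)-7-methoxy-2-[3-methoxy-4-(triisopropylsilyloxy)phenyl]-3-[(triisopropylsilyloxy)methyl]-2,3-dihydro-1-benzofuran-5-yl}methyl)oxolan-2-one | COc1cc(C[C@H]2C(=O)OC[C@@H]2Cc2cc(OC)c3c(c2)[C@H](CO[Si](C(C)C)(C(C)C)C(C)C)[C@@H](c2ccc(O[Si](C(C)C)(C(C)C)C(C)C)c(OC)c2)O3)ccc1O[Si](C(C)C)(C(C)C)C(C)C | intermediate
28 | lappaol A | COc1cc(C[C@H]2C(=O)OC[C@@H]2Cc2cc(OC)c3c(c2)[C@H](CO)[C@@H](c2ccc(O)c(OC)c2)O3)ccc1O | target

**Step count and risk**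

Total step count: 16. Longest linear sequence: 11 steps (1, 2, 4, 5, 6, 7, 8, 10, 11, 15, 16); side branches are step 3, step 9 and steps 12–14.

Steps most likely to fail:

1. Step 5. The oxidation may take another course: a 2,3-shift of the C2 aryl group, dehydrogenation to the flavone or methanol capture at C3. The acid may also erode the C2 configuration through ring opening. Fallback, from 7 back to 10: the same C4a shift would be driven by a carbene instead of an iodane. The lithium enolate of 7 (LiHMDS, THF, −78 °C) is acylated with 2,2,2-trifluoroethyl trifluoroacetate to the 3-(trifluoroacetyl)flavanone F1. Detrifluoroacetylative diazo transfer (MsN3, Et3N, MeCN, H2O) gives the 3-diazoflavanone F2. Photochemical Wolff rearrangement in methanol contracts the ring and traps the ketene as 10 together with its C3 epimer, the cis ester F3. Brief NaOMe in MeOH at 0 °C equilibrates F3 to the trans ester, so the sequence rejoins the route at 10.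

2. Step 4. Transmetallation of the pinacol boronate may be slow, the base may open the flavanone and racemise it, or facial selectivity may be insufficient. Fallback, from 2 and 22 back to 7: vanillin 22 is mesylated (MsCl, Et3N) to 4-formyl-2-methoxyphenyl methanesulfonate F4. Claisen–Schmidt condensation of F4 with 2 (pyrrolidine, EtOH) gives the 2'-hydroxychalcone F5. NaOAc in refluxing EtOH closes F5 by oxa-Michael addition to the racemic flavanone F6. Preparative chiral SFC then delivers the (2S) enantiomer, which is 7, and the (2R) enantiomer is returned to F5 by base-mediated ring opening and recycled.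

3. Step 10. Magnesium insertion into the hindered, electron-rich bromide may be sluggish, the aryl metal may be protonated or homocoupled, or it may attack a carbonyl group instead of the cyclopropane. Fallback, from 13 back to 21 (steps 10 and 11 are bypassed): bromine–lithium exchange (t-BuLi, THF, −78 °C) and DMF give the 5-carbaldehyde F7. Stobbe condensation with dimethyl succinate (t-BuOK, t-BuOH/THF) gives the (E)-arylidenesuccinic half-ester F8. Rhodium–DuPhos asymmetric hydrogenation, with the ligand antipode chosen for the R product, gives the (R)-2-(arylmethyl)succinic 1-methyl ester F9. Reduction of the ester in the presence of the carboxylate (CaCl2/NaBH4, EtOH) and acid-promoted lactonisation then give 21.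

**Further compounds**

F1 | step 5 | (2S)-6-bromo-8-methoxy-2-[3-methoxy-4-(methylsulfonyloxy)phenyl]-3-(trifluoroacetyl)chroman-4-one (C3 epimers and enol) | O=C1C(C(=O)C(F)(F)F)[C@@H](c2ccc(OS(C)(=O)=O)c(OC)c2)Oc2c(OC)cc(Br)cc12
F2 | step 5 | (2R)-6-bromo-3-diazo-8-methoxy-2-[3-methoxy-4-(methylsulfonyloxy)phenyl]chroman-4-one (same C2 geometry as 7) | O=C1C(=[N+]=[N-])[C@@H](c2ccc(OS(C)(=O)=O)c(OC)c2)Oc2c(OC)cc(Br)cc12
F3 | step 5 | methyl (2S,3R)-5-bromo-7-methoxy-2-[3-methoxy-4-(methylsulfonyloxy)phenyl]-2,3-dihydro-1-benzofuran-3-carboxylate (cis) | COC(=O)[C@H]1[C@@H](c2ccc(OS(C)(=O)=O)c(OC)c2)Oc2c(OC)cc(Br)cc12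
F4 | step 4 | 4-formyl-2-methoxyphenyl methanesulfonate | COc1cc(C=O)ccc1OS(C)(=O)=O
F5 | step 4 | (E)-1-(5-bromo-2-hydroxy-3-methoxyphenyl)-3-[3-methoxy-4-(methylsulfonyloxy)phenyl]prop-2-en-1-one | COc1cc(/C=C/C(=O)c2cc(Br)cc(OC)c2O)ccc1OS(C)(=O)=O
F6 | step 4 | racemic 6-bromo-8-methoxy-2-[3-methoxy-4-(methylsulfonyloxy)phenyl]chroman-4-one | O=C1CC(c2ccc(OS(C)(=O)=O)c(OC)c2)Oc2c(OC)cc(Br)cc12
F7 | step 10 | (2S,3R)-7-methoxy-2-[3-methoxy-4-(triisopropylsilyloxy)phenyl]-3-[(triisopropylsilyloxy)methyl]-2,3-dihydro-1-benzofuran-5-carbaldehyde | CC(C)[Si](OC[C@@H]1[C@@H](c2ccc(O[Si](C(C)C)(C(C)C)C(C)C)c(OC)c2)Oc2c(OC)cc(C=O)cc12)(C(C)C)C(C)C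
F8 | step 10 | (E)-3-(methoxycarbonyl)-4-{(2S,3R)-7-methoxy-2-[3-methoxy-4-(triisopropylsilyloxy)phenyl]-3-[(triisopropylsilyloxy)methyl]-2,3-dihydro-1-benzofuran-5-yl}but-3-enoic acid | COC(=O)/C(CC(=O)O)=C/c1cc(OC)c2c(c1)[C@H](CO[Si](C(C)C)(C(C)C)C(C)C)[C@@H](c1ccc(O[Si](C(C)C)(C(C)C)C(C)C)c(OC)c1)O2
F9 | step 10 | (3R)-3-(methoxycarbonyl)-4-{(2S,3R)-7-methoxy-2-[3-methoxy-4-(triisopropylsilyloxy)phenyl]-3-[(triisopropylsilyloxy)methyl]-2,3-dihydro-1-benzofuran-5-yl}butanoic acid | OC(=O)C[C@@H](Cc1cc(OC)c2c(c1)[C@H](CO[Si](C(C)C)(C(C)C)C(C)C)[C@@H](c1ccc(O[Si](C(C)C)(C(C)C)C(C)C)c(OC)c1)O2)C(=O)OC
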